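## Structural features

The target is a tricyclic germacranolide: a ten-membered carbocycle (C1–C10) is bridged by an oxygen between C3 and C10, which with the C1 ketone and C2 makes a 3(2H)-furanone, and it is trans-fused at C7/C8 to an α-methylene-γ-butyrolactone (C11, C12, C13, lactone oxygen on C8). C4=C5 is a Z trisubstituted alkene conjugated through C3 with the furanone, and C6 carries the ester of (2R,3R)-2,3-dimethyloxirane-2-carboxylic acid (epoxyangelic acid). C6 (S), C7 (R) and C8 (S) are contiguous, the quaternary C10 (R) is separated from C8 only by the C9 methylene, and two further centres sit in the oxirane. The fragile groups are the exocyclic methylene lactone (a Michael acceptor and a ready partner for carbo- and acylpalladation), the oxirane, the allylic ester at C6 and the cross-conjugated vinylogous ester. The real difficulty is closing a strained ten-membered ring that holds a Z alkene and, after bridging, a bicyclic enol ether, with four stereocentres already in place. The feature exploited is that C3 is a single carbonyl-level carbon between the alkene carbon C4 and the two-carbon unit C2–C1 on the tertiary carbinol C10, so C3 can be carbon monoxide inserted between a C4 vinyl iodide and a terminal C1≡C2 alkyne, and the γ-hydroxy ynone so formed is the direct precursor of the furanone. A centre-by-centre comparison of the open-chain iodoalkene alkynol, the ten-membered ynone and the target (C6, C7, C8, C10, both oxirane carbons, C4=C5 geometry) shows the same configuration throughout, and the one design refinement is that the methylene lactone is carried through the Pd(PPh3)4/CuI carbonylation as its dimethylamine adduct.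

## Logic of the disconnections

**31 back to 30.** The O–C3 bond of the furanone is cut and the C1 carbonyl oxygen removed, which leaves the C10 hydroxyl, the C1≡C2 alkyne and the C3 ketone. A 3(2H)-furanone is the cycloisomer of a γ-hydroxy ynone, so the oxygen bridge need not be carried through the macrocyclisation. The gain is one ring fewer and a less strained bicycle. The forward step must hydrate regioselectively at C1 without touching the methylene lactone or the oxirane, which calls for Ph3PAuCl/AgOTf under neutral conditions. It is placed after the amine of 28 has been removed, because a basic amine would bind the gold cation.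

**30 back to 28.** No skeletal bond is cut; the C11=C13 double bond is traced back to a C13–N bond. In 30 the methylene sits 1,5 to C4 and 1,6 to C3, well placed for 5-exo carbopalladation or 6-exo acylpalladation, either of which would outrun a ten-membered closure. In 28 and 26 that alkene does not exist, so the key step is freed of its most likely side reaction. The forward step must regenerate the alkene under conditions mild enough for the ynone: N-methylation and elimination with bicarbonate.

**28 back to 26 and 27.** C3–C4 and C2–C3 are cut, and C3 becomes 27. This is the only place where one inserted atom opens the ring and leaves two simple termini, a Z vinyl iodide and a terminal alkyne. The gain is an acyclic chain on a lactone. The forward step must insert 27 before alkynyl transfer, close the ring in preference to oligomerising, and keep the Z geometry.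

**26 back to 20 and 24.** The acyl–O6 bond is cut. The acid-sensitive oxirane ester then enters late, after all strongly basic and reducing steps, and 24 is made separately as one enantiomer. The forward step must acylate the secondary allylic hydroxyl with a hindered acid in the presence of the tertiary C10 hydroxyl.

**24 back to 21 through 23 and 22.** The two oxirane C–O bonds are cut and the carboxyl is taken back to a primary alcohol. An allylic alcohol allows reagent-controlled epoxidation, which the acid itself does not. The forward steps must keep the Z geometry of 21 and deliver oxygen to one face.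

**20 back to 18 through 19.** The silyl groups on O6 and on the alkyne terminus are restored and the C11–C13 bond is cut. The one-carbon unit is added to the lactone enolate as an iminium ion, so the mask and the methylene carbon arrive in one step. The forward step must enolise the lactone while the alkyne is capped, since a free acetylide would also be aminomethylated, and it must not dehydroiodinate the vinyl iodide.

**18 back to 16 through 17.** The lactone C12–O8 bond is opened to the tert-butyl ester and the C10–CH3 bond is cut, which gives a β-hydroxy ynone. The free C8 hydroxyl is needed to direct the methyl addition, so lactonisation must come after it. The forward steps must add methyl 1,2 to the ynone on one face and then close only the 12,8-lactone.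

**16 back to 13 and 15 (15 from 14).** The C8–C9 bond is cut in the aldol sense. This joins a four-carbon ynone unit to the C8 aldehyde and sets C8 from the existing C6/C7 pair. The forward step must follow Felkin and 1,3-anti induction, which reinforce each other in this 2,3-anti aldehyde.

**13 back to 10 through 12 and 11.** Only functional groups change: aldehyde from amide from imide, silyl ether from hydroxyl. The forward steps must not epimerise C7 or reduce the tert-butyl ester.

**10 back to 4 and 8 (4 from 1 and 2; 8 from 5 through 7).** The C6–C7 bond is cut. One auxiliary-controlled anti-aldol sets C6 and C7 and brings in the complete Z iodoalkene, so no hydrometallation is needed later in the presence of esters. The forward step must give the anti adduct and keep the geometry of the β-iodoenal.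

## Other disconnections considered

Alternative 1: The cut is the C4=C5 double bond, traced back to C4–S and C5–S bonds in the eleven-membered cyclic sulfone A2. The forward key step is a Ramberg–Bäcklund contraction: halogenation at C4 with CBr2F2 on KOH/Al2O3, 1,3-elimination and loss of sulfur dioxide would give the ten-membered carbocycle A1.
- In its favour: the large ring is first closed as a C–S bond in an eleven-membered ring, which is an easier and better-precedented macrocyclisation than any ten-membered C–C closure. On this point it is the better plan. The furanone is already present and the position of the alkene is unambiguous.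
- Against it: the mechanism does not fix the geometry of a trisubstituted alkene, so the Z outcome would rest on ring constraints alone. The strongly basic medium and the difluorocarbene by-product meet a furanone with acidic positions and three silyl or benzyl ethers.
- Comparison: A1 still lacks the lactone and the ester. Unveiling O6, oxidising C12 twice, lactonising and esterifying would cost at least five steps after the key step, against two in the chosen plan. Neither key step forms a stereocentre. The chosen plan sets the alkene geometry earlier by a stereospecific hydroalumination and only has to retain it.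

Alternative 2: The cut is C11–C12 and C12–O8 of the lactone. The forward key step is a cyclocarbonylation of the homopropargylic alcohol A4 with PdCl2(PPh3)2 and SnCl2 under carbon monoxide, which would give the tricyclic methylene lactone A3.
- In its favour: the reaction type is known for exactly this substructure, which the chosen key step is not, and the methylene lactone is made late so that no mask is needed. On both points it is the better plan. A3 is two steps from the target (desilylation, esterification), which equals the two steps after the chosen key step.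
- Against it: it addresses neither the ten-membered ring nor the furanone. A4 must already be the bridged bicycle with an ethynyl group on the C7 stereocentre, so the hardest problem stays upstream and unsolved. The SnCl2 medium is Lewis acidic and meets the vinylogous ester and the silyl ether.
- Comparison: mechanistically it is the safer single step, but strategically it only moves the difficulty. The chosen plan closes the large ring and prepares the furanone in one event.

Alternative 3: The cut is the C6–C7 bond. The forward key step is a [2,3]-Wittig ring contraction: n-BuLi would deprotonate C6 of the thirteen-membered bis-allylic ether A6 and the sigmatropic shift would give the cyclodecenynol A5 with the C6 hydroxyl, the C7 centre and the 11(13)-methylene.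
- In its favour: contraction of large cyclic ethers to medium carbocycles is a precedented tactic, and the thirteen-membered ether is easy to close. It creates C6, C7 and the methylene in the ring-forming step, whereas the chosen key step creates no stereocentre. On stereochemical productivity it is the better plan.
- Against it: lithiation could occur at C6 or at C13, a [1,2]-shift competes, and the C6/C7 relationship depends on how the macrocycle folds in the transition state, which cannot be predicted with confidence. The base is strong.
- Comparison: A5 is far from the target. C1 and C12 must be oxidised, the furanone and lactone closed, the ester added and four silyl groups removed, at least seven steps after the key step. The chosen plan is clearly shorter after ring closure, at the price of an unprecedented closure.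

Key step: step 18

Remark on the chemistry: the temporary C11 centre of 19, 20, 26 and 28 is drawn as the 7,11-trans epimer expected from alkylation anti to the C7 side chain; either epimer gives the same methylene lactone.

## Route

Step 1
Reactants: 1 4-tert-butoxy-4-oxobutanoic acid; 2 (4R)-4-benzyl-1,3-oxazolidin-2-one
Product: 4 tert-butyl 4-[(4R)-4-benzyl-2-oxo-1,3-oxazolidin-3-yl]-4-oxobutanoate, via mixed pivalic anhydride 3 (not isolated)
Conditions: t-BuCOCl, Et3N, THF, −20 °C; then LiCl, 2, −20 °C → rt
Reagents that add atoms: none
Why: N-acylation of the oxazolidinone through a mixed anhydride (LiCl/Et3N protocol) needs no strong base and leaves the tert-butyl ester alone; no stereocentre is formed.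

Step 2
Reactants: 5 but-2-yn-1-ol
Product: 7 (2Z)-3-iodobut-2-en-1-ol, via cyclic vinylalanate 6 (not isolated)
Conditions: NaAlH2(OCH2CH2OCH3)2, THF, 0 °C → rt; then I2, THF, −78 → 0 °C
Reagents that add atoms: iodine, II
Why: Alkoxide-directed trans-hydroalumination puts aluminium on the distal alkyne carbon in a five-membered alanate, and iodinolysis with retention gives the Z iodide with iodine cis to the carbinol carbon.

Step 3
Reactants: 7 (2Z)-3-iodobut-2-en-1-ol
Product: 8 (2Z)-3-iodobut-2-enal
Conditions: MnO2, CH2Cl2, rt, dark
Reagents that add atoms: none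
Why: Heterogeneous allylic oxidation with MnO2 is neutral, so the Z geometry of the β-iodoenal should survive; the aldehyde is used at once.

Step 4
Reactants: 4 tert-butyl 4-[(4R)-4-benzyl-2-oxo-1,3-oxazolidin-3-yl]-4-oxobutanoate; 8 (2Z)-3-iodobut-2-enal
Product: 10 tert-butyl (3S,4R,5Z)-3-[(4R)-4-benzyl-2-oxo-1,3-oxazolidine-3-carbonyl]-4-hydroxy-6-iodohept-5-enoate, via trimethylsilyl ether 9 (not isolated)
Conditions: MgCl2 (20 mol%), Et3N, Me3SiCl, EtOAc, rt; then 1 M HCl, THF, 0 °C
Reagents that add atoms: none
Why: Evans MgCl2-catalysed direct anti-aldol of an N-acyloxazolidinone with a non-enolisable enal; the magnesium-chelated Z enolate is attacked on the face away from the benzyl group through a boat-like transition state, which should give the 6,7-anti adduct with C7 (3S) and C6 (4R) as drawn, while silylation of the aldolate turns the catalyst over.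

Step 5
Reactants: 10 tert-butyl (3S,4R,5Z)-3-[(4R)-4-benzyl-2-oxo-1,3-oxazolidine-3-carbonyl]-4-hydroxy-6-iodohept-5-enoate
Product: 11 tert-butyl (3S,4R,5Z)-4-hydroxy-6-iodo-3-[methoxy(methyl)carbamoyl]hept-5-enoate
Conditions: Al(CH3)3, MeNH(OMe)·HCl, CH2Cl2, −20 → 0 °C
Reagents that add atoms: N,O-dimethylhydroxylamine hydrochloride, CNOC.Cl
Why: Aluminium amide transamination of a β-hydroxy imide, assisted by the free C6 hydroxyl, attacks the exocyclic imide carbonyl in preference to the tert-butyl ester and leaves C7 untouched; auxiliary 2 is recovered.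

Step 6
Reactants: 11 tert-butyl (3S,4R,5Z)-4-hydroxy-6-iodo-3-[methoxy(methyl)carbamoyl]hept-5-enoate
Product: 12 tert-butyl (3S,4R,5Z)-4-[(tert-butyldimethylsilyl)oxy]-6-iodo-3-[methoxy(methyl)carbamoyl]hept-5-enoate
Conditions: t-BuMe2SiOTf, 2,6-lutidine, CH2Cl2, −78 °C
Reagents that add atoms: tert-butyldimethylsilyl trifluoromethanesulfonate, CC(C)(C)[Si](C)(C)OS(=O)(=O)C(F)(F)F
Why: O-silylation of the secondary allylic alcohol; at −78 °C the silyl triflate should not cleave the tert-butyl ester.

Step 7
Reactants: 12 tert-butyl (3S,4R,5Z)-4-[(tert-butyldimethylsilyl)oxy]-6-iodo-3-[methoxy(methyl)carbamoyl]hept-5-enoate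
Product: 13 tert-butyl (3S,4R,5Z)-4-[(tert-butyldimethylsilyl)oxy]-3-formyl-6-iodohept-5-enoate
Conditions: (i-Bu)2AlH, THF, −78 °C; aqueous KNaC4H4O6
Reagents that add atoms: none
Why: Weinreb amide reduction stops at the chelated hemiaminal, so the aldehyde appears only on work-up; the tert-butyl ester reacts more slowly and the cold, non-basic conditions should preserve the α-centre C7.

Step 8
Reactants: 14 4-(trimethylsilyl)but-3-yn-2-one
Product: 15 trimethyl{[4-(trimethylsilyl)but-1-en-3-yn-2-yl]oxy}silane
Conditions: LiN(SiMe3)2, THF, −78 °C; then Me3SiCl, −78 → 0 °C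
Reagents that add atoms: chlorotrimethylsilane, C[Si](C)(C)Cl
Why: Kinetic enolisation of the methyl ketone (the only enolisable site) and O-silylation give the enol silane for a Mukaiyama aldol; the hindered amide base avoids addition to the ynone.

Step 9
Reactants: 13 tert-butyl (3S,4R,5Z)-4-[(tert-butyldimethylsilyl)oxy]-3-formyl-6-iodohept-5-enoate; 15 trimethyl{[4-(trimethylsilyl)but-1-en-3-yn-2-yl]oxy}silane
Product: 16 tert-butyl (3R,4R,5Z)-4-[(tert-butyldimethylsilyl)oxy]-3-[(1S)-1-hydroxy-3-oxo-5-(trimethylsilyl)pent-4-yn-1-yl]-6-iodohept-5-enoate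
Conditions: BF3·OEt2, CH2Cl2, −78 °C; aqueous NaHCO3
Reagents that add atoms: none
Why: Mukaiyama aldol through an open transition state; in this 2,3-anti α-branched β-silyloxy aldehyde the Felkin preference at C7 and the 1,3-anti preference from the C6 silyloxy dipole point to the same face, which should give the 8S carbinol.

Step 10
Reactants: 16 tert-butyl (3R,4R,5Z)-4-[(tert-butyldimethylsilyl)oxy]-3-[(1S)-1-hydroxy-3-oxo-5-(trimethylsilyl)pent-4-yn-1-yl]-6-iodohept-5-enoate
Product: 17 tert-butyl (3R,4R,5Z)-4-[(tert-butyldimethylsilyl)oxy]-3-[(1S,3R)-1,3-dihydroxy-3-methyl-5-(trimethylsilyl)pent-4-yn-1-yl]-6-iodohept-5-enoate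
Conditions: CH3MgBr (3 equiv), CH2Cl2/Et2O, −78 °C; aqueous NH4Cl
Reagents that add atoms: methylmagnesium bromide, C[Mg]Br
Why: Chelation-controlled Grignard addition to a β-hydroxy ketone: the first equivalent makes the bromomagnesium C8 alkoxide, which holds the ynone carbonyl in a six-membered half-chair chelate, and external axial attack by a second equivalent should give the 8,10-syn diol (10R); the non-chelate dipole model predicts the same sense, and the silyl cap on the alkyne with the low temperature secures 1,2-addition.

Step 11
Reactants: 17 tert-butyl (3R,4R,5Z)-4-[(tert-butyldimethylsilyl)oxy]-3-[(1S,3R)-1,3-dihydroxy-3-methyl-5-(trimethylsilyl)pent-4-yn-1-yl]-6-iodohept-5-enoate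
Product: 18 (4R,5S)-4-[(1R,2Z)-1-[(tert-butyldimethylsilyl)oxy]-3-iodobut-2-en-1-yl]-5-[(2R)-2-hydroxy-2-methyl-4-(trimethylsilyl)but-3-yn-1-yl]oxolan-2-one
Conditions: TsOH·H2O (10 mol%), toluene, 50 °C
Reagents that add atoms: none
Why: Acid-catalysed 5-exo-trig lactonisation of a γ-hydroxy tert-butyl ester with loss of tert-butanol; O6 is silylated and the tertiary C10 hydroxyl would need a seven-membered ring, so only the trans 12,8-lactone (from the 7,8-syn array) can form.

Step 12
Reactants: 18 (4R,5S)-4-[(1R,2Z)-1-[(tert-butyldimethylsilyl)oxy]-3-iodobut-2-en-1-yl]-5-[(2R)-2-hydroxy-2-methyl-4-(trimethylsilyl)but-3-yn-1-yl]oxolan-2-one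
Product: 19 (3S,4R,5S)-4-[(1R,2Z)-1-[(tert-butyldimethylsilyl)oxy]-3-iodobut-2-en-1-yl]-3-[(dimethylamino)methyl]-5-[(2R)-2-hydroxy-2-methyl-4-(trimethylsilyl)but-3-yn-1-yl]oxolan-2-one
Conditions: LiN(i-Pr)2 (2.1 equiv), THF, −78 °C; then CH2=NMe2+ I−, −78 → −20 °C
Reagents that add atoms: N,N-dimethylmethyleneiminium iodide, C=[N+](C)C.[I-]
Why: Mannich aminomethylation of the lactone lithium enolate (the C10 alkoxide is a spectator and the alkyne is capped); the base is kept close to two equivalents and cold so that the vinyl iodide is not dehydroiodinated, the iminium ion should enter anti to the C7 side chain, and the new C11 centre is temporary, being lost in step 19.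

Step 13
Reactants: 19 (3S,4R,5S)-4-[(1R,2Z)-1-[(tert-butyldimethylsilyl)oxy]-3-iodobut-2-en-1-yl]-3-[(dimethylamino)methyl]-5-[(2R)-2-hydroxy-2-methyl-4-(trimethylsilyl)but-3-yn-1-yl]oxolan-2-one
Product: 20 (3S,4S,5S)-3-[(dimethylamino)methyl]-4-[(1R,2Z)-1-hydroxy-3-iodobut-2-en-1-yl]-5-[(2R)-2-hydroxy-2-methylbut-3-yn-1-yl]oxolan-2-one
Conditions: Bu4NF, AcOH (1:1), THF, 0 °C → rt
Reagents that add atoms: none
Why: Fluoride desilylation removes the O6 silyl ether and the alkynyl silyl group in one operation; buffering suppresses retro-Michael loss of the amine, and acyl migration to O6 is not expected because it would exchange the trans-disubstituted 12,8-lactone for a less stable cis-disubstituted 12,6-lactone.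

Step 14
Reactants: 21 angelic acid [(2Z)-2-methylbut-2-enoic acid]
Product: 22 (2Z)-2-methylbut-2-en-1-ol
Conditions: LiAlH4, Et2O, 0 °C → rt
Reagents that add atoms: none
Why: Hydride reduction of the carboxylic acid to the allylic alcohol; the trisubstituted alkene is not reduced and keeps its Z geometry.

Step 15
Reactants: 22 (2Z)-2-methylbut-2-en-1-ol
Product: 23 [(2S,3R)-2,3-dimethyloxiran-2-yl]methanol
Conditions: Ti(OiPr)4 (10 mol%), diethyl L-(+)-tartrate (12 mol%), t-BuOOH, 4 Å molecular sieves, CH2Cl2, −20 °C
Reagents that add atoms: tert-butyl hydroperoxide, CC(C)(C)OO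
Why: Sharpless asymmetric epoxidation; the catalyst from Ti(OiPr)4 and the (R,R)-tartrate delivers oxygen to the alkene face that gives the 2S carbinol-bearing centre (the same facial sense that leads to 2S epoxy alcohols from other primary allylic alcohols), and syn addition to the Z alkene keeps the C3 methyl cis to the hydroxymethyl group.

Step 16
Reactants: 23 [(2S,3R)-2,3-dimethyloxiran-2-yl]methanol
Product: 24 (2R,3R)-2,3-dimethyloxirane-2-carboxylic acid
Conditions: TEMPO (20 mol%), PhI(OAc)2, MeCN/H2O, rt
Reagents that add atoms: water, O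
Why: Oxoammonium oxidation of the primary alcohol through the aldehyde hydrate to the acid at near-neutral pH; the α-carbon is quaternary, so nothing can epimerise, and the oxirane is not opened (the descriptor at C2 changes only because the priorities change).

Step 17
Reactants: 20 (3S,4S,5S)-3-[(dimethylamino)methyl]-4-[(1R,2Z)-1-hydroxy-3-iodobut-2-en-1-yl]-5-[(2R)-2-hydroxy-2-methylbut-3-yn-1-yl]oxolan-2-one; 24 (2R,3R)-2,3-dimethyloxirane-2-carboxylic acid
Product: 26 (1R,2Z)-1-[(2S,3R,4S)-4-[(dimethylamino)methyl]-2-[(2R)-2-hydroxy-2-methylbut-3-yn-1-yl]-5-oxooxolan-3-yl]-3-iodobut-2-en-1-yl (2R,3R)-2,3-dimethyloxirane-2-carboxylate, via mixed Yamaguchi anhydride 25 (not isolated)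
Conditions: 2,4,6-Cl3C6H2COCl, Et3N, THF, rt; then 20, DMAP, toluene, rt
Reagents that add atoms: none
Why: Yamaguchi esterification suits the α-quaternary acid; only the secondary allylic O6 is acylated because the tertiary propargylic hydroxyl is inert, and acyl transfer at oxygen leaves C6 unchanged.

Step 18
Reactants: 26 (1R,2Z)-1-[(2S,3R,4S)-4-[(dimethylamino)methyl]-2-[(2R)-2-hydroxy-2-methylbut-3-yn-1-yl]-5-oxooxolan-3-yl]-3-iodobut-2-en-1-yl (2R,3R)-2,3-dimethyloxirane-2-carboxylate; 27 carbon monoxide
Product: 28 (4Z,6S,7R,8S,10R,11S)-13-(dimethylamino)-10-hydroxy-3-oxo-6-{[(2R,3R)-2,3-dimethyloxirane-2-carbonyl]oxy}germacr-4-en-1-yn-12,8-olide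
Conditions: Pd(PPh3)4 (10 mol%), CuI (10 mol%), Et3N, THF, CO (3 bar), 40 °C, syringe-pump addition of 26 to 1 mM
Reagents that add atoms: none
Why: Proposed new method: Zerovalent palladium inserts into the C4–I bond of 26 with retention, carbon monoxide inserts to give the C3 acyl complex of divalent palladium, the alkynylcopper species formed from the terminal alkyne, CuI and Et3N transfers C2 to palladium, and reductive elimination forms C2–C3 and returns the catalyst. The closest known reaction types are the intermolecular carbonylative Sonogashira coupling of vinyl and aryl iodides to ynones and carbonylative Stille macrocyclisations to cross-conjugated macrocyclic ketones; the intramolecular alkynyl version on a ten-membered ring is not established. The ring closes in the reductive elimination from an eleven-membered acyl(alkynyl)palladium chelate, formally a 10-exo-trig acyl substitution at C3 by the acetylide carbon C2. No stereocentre is formed; C6, C7, C8, C10 and the oxirane are spectators, and the Z geometry of C4=C5 carries over because no elementary step breaks the C4–C5 π bond. Insertion before alkynyl transfer is required and is favoured by CO pressure and by the fact that direct coupling would give a far more strained nine-membered enyne, while closure over oligomerisation is favoured by slow addition at high dilution and by the Z alkene and trans lactone, which hold C3 and C2 on the same side. Carbopalladation (5-exo) or acylpalladation (6-exo) of an exocyclic methylene is impossible because C11–C13 is saturated in 26, and the tertiary amine and the tertiary C10 hydroxyl are poor traps for the acyl complex.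

Step 19
Reactants: 28 (4Z,6S,7R,8S,10R,11S)-13-(dimethylamino)-10-hydroxy-3-oxo-6-{[(2R,3R)-2,3-dimethyloxirane-2-carbonyl]oxy}germacr-4-en-1-yn-12,8-olide
Product: 30 (4Z,6S,7R,8S,10R)-10-hydroxy-3-oxo-6-{[(2R,3R)-2,3-dimethyloxirane-2-carbonyl]oxy}germacra-4,11(13)-dien-1-yn-12,8-olide, via methiodide 29 (not isolated)
Conditions: CH3I, THF, rt; then aqueous NaHCO3, EtOAc, rt
Reagents that add atoms: none
Why: N-quaternisation followed by E1cB (retro-Michael) elimination of trimethylamine, the closing stage of the classical Eschenmoser α-methylenation; bicarbonate suffices because the leaving group is β to the lactone carbonyl, and C11 becomes sp2 so its configuration is irrelevant.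

Step 20
Reactants: 30 (4Z,6S,7R,8S,10R)-10-hydroxy-3-oxo-6-{[(2R,3R)-2,3-dimethyloxirane-2-carbonyl]oxy}germacra-4,11(13)-dien-1-yn-12,8-olide
Product: 31 (4Z,6S,7R,8S,10R)-3,10-epoxy-1-oxo-6-{[(2R,3R)-2,3-dimethyloxirane-2-carbonyl]oxy}germacra-2,4,11(13)-trien-12,8-olide (CNP0258430.3)
Conditions: Ph3PAuCl (5 mol%), AgOTf (5 mol%), toluene, H2O (2 equiv), rt
Reagents that add atoms: water, O
Why: Gold-catalysed cycloisomerisation of a γ-hydroxy ynone to a 3(2H)-furanone: π-activation by monovalent gold lets water add at C1 (β to the ketone), the 1,3-dione is captured at C3 by the C10 hydroxyl and loses water; no bond to C10 is broken, so its configuration carries over.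

## Compound list

1 | 4-tert-butoxy-4-oxobutanoic acid (mono-tert-butyl succinate) | CC(C)(C)OC(=O)CCC(=O)O | starting material
2 | (4R)-4-benzyl-1,3-oxazolidin-2-one | O=C1N[C@H](Cc2ccccc2)CO1 | starting material
3 | 4-tert-butoxy-4-oxobutanoic pivalic anhydride | CC(C)(C)OC(=O)CCC(=O)OC(=O)C(C)(C)C | intermediate
4 | tert-butyl 4-[(4R)-4-benzyl-2-oxo-1,3-oxazolidin-3-yl]-4-oxobutanoate | CC(C)(C)OC(=O)CCC(=O)N1[C@H](Cc2ccccc2)COC1=O | intermediate
5 | but-2-yn-1-ol | CC#CCO | starting material
6 | sodium cyclic vinylalanate (2,2-bis(2-methoxyethoxy)-3-methyl-2,5-dihydro-1,2-oxaluminol-2-uide) | CC1=CCO[Al-]1(OCCOC)OCCOC.[Na+] | intermediate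
7 | (2Z)-3-iodobut-2-en-1-ol | OC/C=C(/C)I | intermediate
8 | (2Z)-3-iodobut-2-enal | O=C/C=C(/C)I | intermediate
9 | tert-butyl (3S,4R,5Z)-3-[(4R)-4-benzyl-2-oxo-1,3-oxazolidine-3-carbonyl]-6-iodo-4-[(trimethylsilyl)oxy]hept-5-enoate | CC(C)(C)OC(=O)C[C@H](C(=O)N1[C@H](Cc2ccccc2)COC1=O)[C@@H](O[Si](C)(C)C)/C=C(/C)I | intermediate
10 | tert-butyl (3S,4R,5Z)-3-[(4R)-4-benzyl-2-oxo-1,3-oxazolidine-3-carbonyl]-4-hydroxy-6-iodohept-5-enoate | CC(C)(C)OC(=O)C[C@H](C(=O)N1[C@H](Cc2ccccc2)COC1=O)[C@@H](O)/C=C(/C)I | intermediate
11 | tert-butyl (3S,4R,5Z)-4-hydroxy-6-iodo-3-[methoxy(methyl)carbamoyl]hept-5-enoate | CC(C)(C)OC(=O)C[C@H](C(=O)N(C)OC)[C@@H](O)/C=C(/C)I | intermediate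
12 | tert-butyl (3S,4R,5Z)-4-[(tert-butyldimethylsilyl)oxy]-6-iodo-3-[methoxy(methyl)carbamoyl]hept-5-enoate | CC(C)(C)OC(=O)C[C@H](C(=O)N(C)OC)[C@@H](O[Si](C)(C)C(C)(C)C)/C=C(/C)I | intermediate
13 | tert-butyl (3S,4R,5Z)-4-[(tert-butyldimethylsilyl)oxy]-3-formyl-6-iodohept-5-enoate | CC(C)(C)OC(=O)C[C@H](C=O)[C@@H](O[Si](C)(C)C(C)(C)C)/C=C(/C)I | intermediate
14 | 4-(trimethylsilyl)but-3-yn-2-one | CC(=O)C#C[Si](C)(C)C | starting material
15 | trimethyl{[4-(trimethylsilyl)but-1-en-3-yn-2-yl]oxy}silane | C=C(O[Si](C)(C)C)C#C[Si](C)(C)C | intermediate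
16 | tert-butyl (3R,4R,5Z)-4-[(tert-butyldimethylsilyl)oxy]-3-[(1S)-1-hydroxy-3-oxo-5-(trimethylsilyl)pent-4-yn-1-yl]-6-iodohept-5-enoate | CC(C)(C)OC(=O)C[C@H]([C@@H](O)CC(=O)C#C[Si](C)(C)C)[C@@H](O[Si](C)(C)C(C)(C)C)/C=C(/C)I | intermediate
17 | tert-butyl (3R,4R,5Z)-4-[(tert-butyldimethylsilyl)oxy]-3-[(1S,3R)-1,3-dihydroxy-3-methyl-5-(trimethylsilyl)pent-4-yn-1-yl]-6-iodohept-5-enoate | CC(C)(C)OC(=O)C[C@H]([C@@H](O)C[C@@](C)(O)C#C[Si](C)(C)C)[C@@H](O[Si](C)(C)C(C)(C)C)/C=C(/C)I | intermediate
18 | (4R,5S)-4-[(1R,2Z)-1-[(tert-butyldimethylsilyl)oxy]-3-iodobut-2-en-1-yl]-5-[(2R)-2-hydroxy-2-methyl-4-(trimethylsilyl)but-3-yn-1-yl]oxolan-2-one | C1C(=O)O[C@@H](C[C@@](C)(O)C#C[Si](C)(C)C)[C@@H]1[C@@H](O[Si](C)(C)C(C)(C)C)/C=C(/C)I | intermediate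
19 | (3S,4R,5S)-4-[(1R,2Z)-1-[(tert-butyldimethylsilyl)oxy]-3-iodobut-2-en-1-yl]-3-[(dimethylamino)methyl]-5-[(2R)-2-hydroxy-2-methyl-4-(trimethylsilyl)but-3-yn-1-yl]oxolan-2-one | CN(C)C[C@H]1C(=O)O[C@@H](C[C@@](C)(O)C#C[Si](C)(C)C)[C@@H]1[C@@H](O[Si](C)(C)C(C)(C)C)/C=C(/C)I | intermediate
20 | (3S,4S,5S)-3-[(dimethylamino)methyl]-4-[(1R,2Z)-1-hydroxy-3-iodobut-2-en-1-yl]-5-[(2R)-2-hydroxy-2-methylbut-3-yn-1-yl]oxolan-2-one | CN(C)C[C@H]1C(=O)O[C@@H](C[C@@](C)(O)C#C)[C@@H]1[C@@H](O)/C=C(/C)I | intermediate
21 | angelic acid [(2Z)-2-methylbut-2-enoic acid] | C/C=C(/C)C(=O)O | starting material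
22 | (2Z)-2-methylbut-2-en-1-ol | C/C=C(/C)CO | intermediate
23 | [(2S,3R)-2,3-dimethyloxiran-2-yl]methanol | OC[C@]1(C)O[C@@H]1C | intermediate
24 | (2R,3R)-2,3-dimethyloxirane-2-carboxylic acid | OC(=O)[C@]1(C)O[C@@H]1C | intermediate
25 | (2R,3R)-2,3-dimethyloxirane-2-carboxylic 2,4,6-trichlorobenzoic anhydride | O=C(OC(=O)[C@]1(C)O[C@@H]1C)c1c(Cl)cc(Cl)cc1Cl | intermediate
26 | (1R,2Z)-1-[(2S,3R,4S)-4-[(dimethylamino)methyl]-2-[(2R)-2-hydroxy-2-methylbut-3-yn-1-yl]-5-oxooxolan-3-yl]-3-iodobut-2-en-1-yl (2R,3R)-2,3-dimethyloxirane-2-carboxylate (masked key-step precursor) | CN(C)C[C@H]1C(=O)O[C@@H](C[C@@](C)(O)C#C)[C@@H]1[C@@H](OC(=O)[C@]2(C)O[C@@H]2C)/C=C(/C)I | intermediate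
27 | carbon monoxide | [C-]#[O+] | starting material
28 | (4Z,6S,7R,8S,10R,11S)-13-(dimethylamino)-10-hydroxy-3-oxo-6-{[(2R,3R)-2,3-dimethyloxirane-2-carbonyl]oxy}germacr-4-en-1-yn-12,8-olide (masked key-step product) | CN(C)C[C@H]1C(=O)O[C@H]2C[C@@](C)(O)C#CC(=O)/C(C)=C\[C@H](OC(=O)[C@]3(C)O[C@@H]3C)[C@H]12 | intermediate
29 | N-methyl iodide (trimethylammonium iodide) of 28 | C[N+](C)(C)C[C@H]1C(=O)O[C@H]2C[C@@](C)(O)C#CC(=O)/C(C)=C\[C@H](OC(=O)[C@]3(C)O[C@@H]3C)[C@H]12.[I-] | intermediate
30 | (4Z,6S,7R,8S,10R)-10-hydroxy-3-oxo-6-{[(2R,3R)-2,3-dimethyloxirane-2-carbonyl]oxy}germacra-4,11(13)-dien-1-yn-12,8-olide (key-step product, unmasked) | C=C1C(=O)O[C@H]2C[C@@](C)(O)C#CC(=O)/C(C)=C\[C@H](OC(=O)[C@]3(C)O[C@@H]3C)[C@H]12 | intermediate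
31 | (4Z,6S,7R,8S,10R)-3,10-epoxy-1-oxo-6-{[(2R,3R)-2,3-dimethyloxirane-2-carbonyl]oxy}germacra-2,4,11(13)-trien-12,8-olide (CNP0258430.3) | C=C1C(=O)O[C@H]2C[C@@]3(C)OC(=CC3=O)/C(C)=C\[C@H](OC(=O)[C@]3(C)O[C@@H]3C)[C@H]12 | target

## Step count and least certain steps

Total step count: 20. Longest linear sequence: 15 steps (steps 2, 3, 4, 5, 6, 7, 9, 10, 11, 12, 13, 17, 18, 19, 20, from 5 to 31). Step 1, step 8 and steps 14–16 are side branches that join the main line at steps 4, 9 and 17.

**Step 18 (key step, the one step that goes beyond known chemistry).** The most likely failure is that ring closure loses to intermolecular coupling, or that alkynyl transfer happens before carbon monoxide insertion, because the acyl(alkynyl)palladium intermediate must pass through a strained medium-ring chelate. Partial onward cyclisation of the ynone towards the furanone under the basic conditions would be harmless. The fallback uses known reactions only and runs from 26 back to 28. A Stille coupling of the vinyl iodide of 26 with Bu3SnCH2OH (Pd(PPh3)4, dioxane, 80 °C; no amine base and no copper, so the terminal alkyne stays a spectator) should give the Z allylic alcohol F1. Oxidation with MnO2 should give the Z enal F2, which cannot form a lactol because O6 is acylated. Iodination of the alkyne terminus (N-iodosuccinimide, AgNO3 cat.) should give the iodoalkyne F3. A Nozaki–Hiyama–Kishi macrocyclisation (CrCl2, NiCl2 cat., THF, high dilution) should then close C2–C3 to the ten-membered propargylic alcohol F4 (either C3 epimer), and MnO2 oxidation of this doubly activated carbinol returns to 28.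

**Step 4.** The most likely failure is erosion of the Z geometry or loss of iodide by addition–elimination of triethylamine or chloride at the β-iodoenal during the long reaction at room temperature, together with a modest anti/syn preference for the succinate-type imide. The fallback runs from 4 (with 5 as the source of the aldehyde) back to 10 and brings the iodine in after the aldol. MnO2 oxidation of 5 gives but-2-ynal F5, and the same anti-aldol with 4 should give the propargylic alcohol F6. Trans-hydrosilylation with Et3SiH and [Cp*Ru(MeCN)3]PF6, which places silicon on the carbon distal to the hydroxyl, should give the Z vinylsilane F7. Iododesilylation with N-iodosuccinimide, with retention, should give 10.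

**Step 10.** The most likely failure is poor facial selectivity at C10, because a loosely held or aggregated magnesium chelate can be attacked from either face and the two groups on the new centre are both small. Retro-aldol cleavage of the magnesium aldolate is a second risk. The fallback runs from 16 back to 18 and changes from chelate control to dipole control. Silylation of the C8 hydroxyl (Et3SiOTf, 2,6-lutidine) gives the triethylsilyl ether F8. The non-basic reagent from CH3Li and CeCl3 then adds methyl under the open dipole-minimised model, which predicts the same sense, to give the tertiary alcohol F9. TsOH·H2O in wet toluene removes the triethylsilyl group and closes the lactone to 18.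

**Step 20.** The most likely failure is slow or unselective hydration of an alkyne buried in a strained ring beside a cross-conjugated enone, with competing ionisation of the tertiary propargylic alcohol or Lewis-acid opening of the oxirane. The fallback runs from 28 back to 31 and forms the furanone before the methylene lactone is unmasked. Conjugate addition of Et2NH to the ynone gives the β-aminoenone F10. Aqueous acetic acid hydrolyses and cyclises it to the masked furanone F11. CH3I, then aqueous NaHCO3, through the methiodide F12, unveils the methylene lactone and gives 31.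

## Further compounds

F1 | step 18 | Z allylic alcohol: 26 with the iodine on C4 replaced by a hydroxymethyl group (C3 carbinol) | CN(C)C[C@H]1C(=O)O[C@@H](C[C@@](C)(O)C#C)[C@@H]1[C@@H](OC(=O)[C@]2(C)O[C@@H]2C)/C=C(/C)CO
F2 | step 18 | Z enal: 26 with the iodine on C4 replaced by a formyl group (C3 aldehyde) | CN(C)C[C@H]1C(=O)O[C@@H](C[C@@](C)(O)C#C)[C@@H]1[C@@H](OC(=O)[C@]2(C)O[C@@H]2C)/C=C(/C)C=O
F3 | step 18 | iodoalkyne: F2 with iodine on the alkyne terminus C2 | CN(C)C[C@H]1C(=O)O[C@@H](C[C@@](C)(O)C#CI)[C@@H]1[C@@H](OC(=O)[C@]2(C)O[C@@H]2C)/C=C(/C)C=O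
F4 | step 18 | ten-membered propargylic alcohol: 28 with a C3 carbinol in place of the C3 ketone (either C3 epimer) | CN(C)C[C@H]1C(=O)O[C@H]2C[C@@](C)(O)C#CC(O)/C(C)=C\[C@H](OC(=O)[C@]3(C)O[C@@H]3C)[C@H]12
F5 | step 4 | but-2-ynal | CC#CC=O
F6 | step 4 | tert-butyl (3S,4R)-3-[(4R)-4-benzyl-2-oxo-1,3-oxazolidine-3-carbonyl]-4-hydroxyhept-5-ynoate | CC(C)(C)OC(=O)C[C@H](C(=O)N1[C@H](Cc2ccccc2)COC1=O)[C@@H](O)C#CC
F7 | step 4 | Z vinylsilane: 10 with triethylsilyl in place of iodine | CC(C)(C)OC(=O)C[C@H](C(=O)N1[C@H](Cc2ccccc2)COC1=O)[C@@H](O)/C=C(/C)[Si](CC)(CC)CC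
F8 | step 10 | C8 triethylsilyl ether of 16 | CC(C)(C)OC(=O)C[C@H]([C@@H](O[Si](CC)(CC)CC)CC(=O)C#C[Si](C)(C)C)[C@@H](O[Si](C)(C)C(C)(C)C)/C=C(/C)I
F9 | step 10 | C8 triethylsilyl ether of 17 | CC(C)(C)OC(=O)C[C@H]([C@@H](O[Si](CC)(CC)CC)C[C@@](C)(O)C#C[Si](C)(C)C)[C@@H](O[Si](C)(C)C(C)(C)C)/C=C(/C)I
F10 | step 20 | β-aminoenone: diethylamine adduct of 28 at C1 (enamine geometry not fixed) | CN(C)C[C@H]1C(=O)O[C@H]2C[C@@](C)(O)C(N(CC)CC)=CC(=O)/C(C)=C\[C@H](OC(=O)[C@]3(C)O[C@@H]3C)[C@H]12
F11 | step 20 | masked furanone: 13-(dimethylamino)-11,13-dihydro derivative of 31 (11S) | CN(C)C[C@H]1C(=O)O[C@H]2C[C@@]3(C)OC(=CC3=O)/C(C)=C\[C@H](OC(=O)[C@]4(C)O[C@@H]4C)[C@H]12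
F12 | step 20 | N-methyl iodide of F11 | C[N+](C)(C)C[C@H]1C(=O)O[C@H]2C[C@@]3(C)OC(=CC3=O)/C(C)=C\[C@H](OC(=O)[C@]4(C)O[C@@H]4C)[C@H]12.[I-]
A1 | alternative 1 | ten-membered (4Z)-furanone carbocycle with O6 p-methoxybenzyl ether and O8 and O12 tert-butyldimethylsilyl ethers | C=C(CO[Si](C)(C)C(C)(C)C)[C@@H]1[C@@H](O[Si](C)(C)C(C)(C)C)C[C@@]2(C)OC(=CC2=O)/C(C)=C\[C@@H]1OCc3ccc(OC)cc3
A2 | alternative 1 | eleven-membered cyclic sulfone with the sulfonyl group between C4 and C5 (C4 epimer not fixed) | C=C(CO[Si](C)(C)C(C)(C)C)[C@@H]1[C@@H](O[Si](C)(C)C(C)(C)C)C[C@@]2(C)OC(=CC2=O)C(C)S(=O)(=O)C[C@@H]1OCc3ccc(OC)cc3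
A3 | alternative 2 | tricyclic α-methylene lactone with O6 triethylsilyl ether | C=C1C(=O)O[C@H]2C[C@@]3(C)OC(=CC3=O)/C(C)=C\[C@H](O[Si](CC)(CC)CC)[C@H]12
A4 | alternative 2 | bicyclic furanone with C7 ethynyl, free C8 hydroxyl and O6 triethylsilyl ether | C#C[C@@H]1[C@@H](O)C[C@@]2(C)OC(=CC2=O)/C(C)=C\[C@@H]1O[Si](CC)(CC)CC
A5 | alternative 3 | ten-membered cyclodecenynol with C6 hydroxyl and C7 silyloxypropenyl group | C1[C@@](C)(O[Si](C)(C)C)[C@@H](O[Si](C)(C)C(C)(C)C)C#C/C(C)=C\[C@H](O)[C@H](C(=C)CO[Si](C)(C)C(C)(C)C)[C@H]1O[Si](C)(C)C(C)(C)C
A6 | alternative 3 | thirteen-membered bis-allylic ether with oxygen between C6 and C13 and a C7=C11 double bond | C1[C@@](C)(O[Si](C)(C)C)[C@@H](O[Si](C)(C)C(C)(C)C)C#C/C(C)=C\COC/C(CO[Si](C)(C)C(C)(C)C)=C/[C@H]1O[Si](C)(C)C(C)(C)C
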